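The route builds the ten-membered carbocycle (C1–C10) bare and adds the lactone region afterwards. With C6 as a ketone, C7 and C8 are the α and β carbons of an enone. One copper-catalysed boryl conjugate addition with enolate alkylation then forms C8–B (a masked C8–O) and C7–C11 and sets both stereocentres; C11–C12 later closes the five-membered lactone ring (O–C6–C7–C11–C12). The precursor is the cross-conjugated (2Z,6E,9E)-4-silyloxy-3,7-dimethylcyclodeca-2,6,9-trienone. Its only stereocentre (C3) comes from (S)-carvone through cis-carveol, and its ring is made by an anionic oxy-Cope expansion followed by Saegusa oxidation.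

Key step: step 7

Remark (numbering): germacrane numbering is used for all ring compounds (ring C1–C10, C14 on C10, C15 on C4, C11–C13 on C7); β is the face of the C7–C11 bond; the SMILES strings are definitive.
Remark (assumption): the acetate unit is introduced as its methyl ester, a spectator group, so that the lactone can close under PPTS; strong acid would endanger the 1(10),4-diene and the allylic silyl ether.
Remark (assumption): the sense of induction of the copper–bisphosphine catalyst on this ring is settled by testing both commercial ligand antipodes; the one giving (8R) is used.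

Step 1
Reactants: 1 (S)-(+)-carvone
Product: 2 (1S,5S)-cis-carveol
Conditions: NaBH4, CeCl3·7H2O, MeOH, −78 → 0 °C
Reagents that add atoms: none
Why: Luche 1,2-reduction of the enone, in which the Ce(III)-activated carbonyl takes hydride axially on the half-chair that keeps the C5 isopropenyl group equatorial, so the new carbinol centre (1S) is cis to that group.

Step 2
Reactants: 2 (1S,5S)-cis-carveol
Product: 3 (1S,5S)-cis-carveol tert-butyldimethylsilyl ether
Conditions: TBSCl, imidazole, DMF, rt
Reagents that add atoms: tert-butyldimethylsilyl chloride, CC(C)(C)[Si](C)(C)Cl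
Why: Imidazole-mediated silylation of a secondary allylic alcohol, which touches no stereocentre.

Step 3
Reactants: 3 (1S,5S)-cis-carveol tert-butyldimethylsilyl ether
Product: 4 (4S,6S)-4-(tert-butyldimethylsilyloxy)-3-methyl-6-(prop-1-en-2-yl)cyclohex-2-en-1-one
Conditions: CrO3, 3,5-dimethylpyrazole, CH2Cl2, −20 °C
Reagents that add atoms: chromium trioxide, O=[Cr](=O)=O
Why: Chromium(VI)–pyrazole allylic C–H oxidation, which takes the only unhindered ring methylene next to the trisubstituted alkene to the enone (the carbinol C–H is shielded by the silyl ether and an isopropenyl group is tolerated in related terpene oxidations); the α-centre need not be preserved because step 5 erases it.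

Step 4
Reactants: 4 (4S,6S)-4-(tert-butyldimethylsilyloxy)-3-methyl-6-(prop-1-en-2-yl)cyclohex-2-en-1-one; 5 vinylmagnesium bromide
Product: 6 (1S,4S,6S)-4-(tert-butyldimethylsilyloxy)-1-ethenyl-3-methyl-6-(prop-1-en-2-yl)cyclohex-2-en-1-ol
Conditions: CeCl3, THF, −78 °C; aq. NH4Cl
Reagents that add atoms: vinylmagnesium bromide (5), C=C[Mg]Br
Why: Organocerium 1,2-addition to the enone carbonyl (non-basic, so the α-isopropenyl ketone is not enolised), with the vinyl group entering anti to the neighbouring isopropenyl group to set the carbinol centre (1S, vinyl trans to isopropenyl).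

Step 5
Reactants: 6 (1S,4S,6S)-4-(tert-butyldimethylsilyloxy)-1-ethenyl-3-methyl-6-(prop-1-en-2-yl)cyclohex-2-en-1-ol
Product: 9 (1Z,5E,8S,9Z)-8-(tert-butyldimethylsilyloxy)-5,9-dimethyl-1-(trimethylsilyloxy)cyclodeca-1,5,9-triene, via potassium alkoxide 7 (not isolated), via potassium enolate 8 (not isolated)
Conditions: KH, 18-crown-6, THF, 25 → 60 °C; then TMSCl, Et3N, −78 °C
Reagents that add atoms: chlorotrimethylsilane, C[Si](C)(C)Cl
Why: Anionic oxy-Cope [3,3] rearrangement through a chair transition state with both alkenyl groups equatorial, which expands the ring by four atoms, makes the new C1=C10 alkene E, keeps the ring Z alkene and delivers the C6–C7 enolate regiospecifically for O-silylation, while C3 is untouched and the former isopropenyl-bearing centre disappears.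

Step 6
Reactants: 9 (1Z,5E,8S,9Z)-8-(tert-butyldimethylsilyloxy)-5,9-dimethyl-1-(trimethylsilyloxy)cyclodeca-1,5,9-triene
Product: 10 (2Z,4S,6E,9E)-4-(tert-butyldimethylsilyloxy)-3,7-dimethylcyclodeca-2,6,9-trien-1-one
Conditions: Pd(OAc)2 (1.1 equiv), MeCN, rt
Reagents that add atoms: none
Why: Ito–Saegusa oxidation, in which Pd(II) forms the C7-bound palladium enolate and syn β-hydride elimination can only use a C8 hydrogen, so the new alkene is C7=C8 and is expected to be E from the extended C6–C7–C8–C9 segment of the ring.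

Step 7
Reactants: 10 (2Z,4S,6E,9E)-4-(tert-butyldimethylsilyloxy)-3,7-dimethylcyclodeca-2,6,9-trien-1-one; 11 bis(pinacolato)diboron; 12 methyl bromoacetate
Product: 14 methyl 2-[(1R,2R,4E,7S,8Z)-7-(tert-butyldimethylsilyloxy)-4,8-dimethyl-10-oxo-2-(4,4,5,5-tetramethyl-1,3,2-dioxaborolan-2-yl)cyclodeca-4,8-dien-1-yl]acetate, via lithium enolate 13 (not isolated)
Conditions: CuCl (5 mol%), Josiphos SL-J001 (6 mol%, antipode giving 8R), LiOtBu (1.05 equiv, premixed with 11), THF, −20 °C, slow addition of 10, no proton source; then 12, DMPU, −78 → −30 °C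
Reagents that add atoms: bis(pinacolato)diboron (11), CC1(C)OB(OC1(C)C)B1OC(C)(C)C(C)(C)O1; methyl bromoacetate (12), BrCC(=O)OC
Why: Proposed new method: ligated Cu–OtBu undergoes σ-bond metathesis with the diboron ate complex to give L*Cu–Bpin, which adds syn across the strained, disubstituted C7=C8 enone with boron on C8, and the copper enolate is released by the lithium alkoxide/borate as a lithium (enoxyborate) enolate that is then C-alkylated at C7 by the bromoacetate in an SN2 step. The closest known reactions are the copper-catalysed enantioselective β-borylation of cyclic enones, the aldol trapping of the boron enolates formed under aprotic conditions, and the alkylation of enoxyborates and of β-silyl or β-boryl enolates; the untested part is the intermolecular alkylation in the same flask on a cross-conjugated macrocyclic trienone. No ring is closed. C8 is set by the chiral bisphosphine on copper (both faces of the E-enone are offered by interconverting ring conformers, so the ligand antipode that gives 8R is matched to the C3-biased ring), and C7 is set by alkylation anti to the C8–B bond with H-8 eclipsing the enolate (A1,3 control), which amounts to net anti addition across the E alkene. Site selectivity for C7=C8 over C4=C5 is secured by the β,β-disubstitution and γ-silyloxy group of the latter, α-alkylation by the cross-conjugated enolate carrying its charge only at C7, and deprotonation at the doubly allylic C9 is suppressed by keeping the alkoxide bound to the diboron and adding the trienone slowly at low temperature.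

Step 8
Reactants: 14 methyl 2-[(1R,2R,4E,7S,8Z)-7-(tert-butyldimethylsilyloxy)-4,8-dimethyl-10-oxo-2-(4,4,5,5-tetramethyl-1,3,2-dioxaborolan-2-yl)cyclodeca-4,8-dien-1-yl]acetate
Product: 16 (3S,6S,7R,8R)-8β-(pinacolboryl)-3β-(tert-butyldimethylsilyloxy)-13-norgermacra-1(10)E,4Z-dien-12,6α-olide, via hydroxy ester 15 (not isolated)
Conditions: NaBH4, CeCl3·7H2O, MeOH/THF, −78 °C; then PPTS (cat.), CH2Cl2, rt
Reagents that add atoms: none
Why: Luche 1,2-reduction followed by acid-catalysed lactonisation (5-exo-trig acyl substitution), in which hydride is expected on the carbonyl face anti to the C7 acetate arm in the conformer with the C7–C8 ring bond near the carbonyl plane, giving the 6α-alkoxide (C6 set under control of C7), the only hydroxyl in the molecule, which therefore closes the trans-fused 12,6-lactone regiospecifically while C8 stays masked as the boronate.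

Step 9
Reactants: 16 (3S,6S,7R,8R)-8β-(pinacolboryl)-3β-(tert-butyldimethylsilyloxy)-13-norgermacra-1(10)E,4Z-dien-12,6α-olide
Product: 18 (3S,6R,7R,8R)-8β-hydroxy-3β-(tert-butyldimethylsilyloxy)-13-norgermacra-1(10)E,4Z-dien-12,6α-olide, via borate ester 17 (not isolated)
Conditions: NaBO3·4H2O, THF/H2O, 0 °C → rt
Reagents that add atoms: sodium perborate, [Na+].[Na+].O[B-]1(O)OO[B-](O)(O)OO1
Why: Perborate oxidation of the secondary alkyl boronate, in which C8 migrates from boron to oxygen with retention to give the 8β-alcohol, while the mild pH spares the lactone, the silyl ether and both alkenes.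

Step 10
Reactants: 19 angelic acid [(Z)-2-methylbut-2-enoic acid]
Product: 20 (Z)-2-methylbut-2-en-1-ol
Conditions: LiAlH4, Et2O, 0 °C
Reagents that add atoms: none
Why: Hydride reduction of the carboxylic acid to the primary allylic alcohol, which leaves the Z alkene unchanged at 0 °C.

Step 11
Reactants: 20 (Z)-2-methylbut-2-en-1-ol
Product: 21 [(2R,3S)-2,3-dimethyloxiran-2-yl]methanol
Conditions: Ti(OiPr)4, D-(−)-diethyl tartrate, TBHP, 4 Å MS, CH2Cl2, −20 °C
Reagents that add atoms: tert-butyl hydroperoxide, CC(C)(C)OO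
Why: Sharpless asymmetric epoxidation, in which the titanium–D-tartrate complex delivers oxygen to the alkene face opposite to the one chosen by L-tartrate (which gives 2S epoxy alcohols), setting C2 as R, while syn addition to the Z alkene fixes C3 as S with the two methyl groups trans.

Step 12
Reactants: 21 [(2R,3S)-2,3-dimethyloxiran-2-yl]methanol
Product: 22 (2S,3S)-2,3-dimethyloxirane-2-carboxylic acid
Conditions: RuCl3 (cat.), NaIO4, MeCN/EtOAc/H2O, rt
Reagents that add atoms: sodium periodate, [Na+].[O-]I(=O)(=O)=O; water, O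
Why: Ruthenium tetroxide oxidation (periodate as terminal oxidant) of the primary alcohol to the acid through the aldehyde hydrate, which leaves the epoxide and both centres untouched (the C2 descriptor changes from R to S only through the priority change).

Step 13
Reactants: 18 (3S,6R,7R,8R)-8β-hydroxy-3β-(tert-butyldimethylsilyloxy)-13-norgermacra-1(10)E,4Z-dien-12,6α-olide; 22 (2S,3S)-2,3-dimethyloxirane-2-carboxylic acid
Product: 24 (3S,6R,7R,8R)-8β-[(2S,3S)-2,3-epoxy-2-methylbutanoyloxy]-3β-(tert-butyldimethylsilyloxy)-13-norgermacra-1(10)E,4Z-dien-12,6α-olide, via mixed anhydride 23 (not isolated)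
Conditions: 2,4,6-trichlorobenzoyl chloride, Et3N, THF, rt; then 18, DMAP, toluene, rt
Reagents that add atoms: (2S,3S)-2,3-dimethyloxirane-2-carboxylic acid (22), OC(=O)[C@@]1(C)O[C@H]1C
Why: Yamaguchi esterification, in which DMAP opens the mixed anhydride at the epoxy-acyl carbonyl and the acylpyridinium acylates the hindered 8β-hydroxyl with retention at C8, the acid having no α-hydrogen and so no way to epimerise.

Step 14
Reactants: 24 (3S,6R,7R,8R)-8β-[(2S,3S)-2,3-epoxy-2-methylbutanoyloxy]-3β-(tert-butyldimethylsilyloxy)-13-norgermacra-1(10)E,4Z-dien-12,6α-olide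
Product: 28 (3S,6R,7R,8R)-8β-[(2S,3S)-2,3-epoxy-2-methylbutanoyloxy]-3β-(tert-butyldimethylsilyloxy)germacra-1(10)E,4Z,11(13)-trien-12,6α-olide, via lactone enolate 25 (not isolated), via Mannich base 26 (not isolated), via methiodide 27 (not isolated)
Conditions: LDA (1.1 equiv), THF, −78 °C; CH2=NMe2+ I−, −78 → 0 °C; then MeI, THF, rt; then aq. NaHCO3, EtOAc
Reagents that add atoms: Eschenmoser's salt (N,N-dimethylmethyleneiminium iodide), C=[N+](C)C.[I-]
Why: α-Methylenation by Mannich reaction and Hofmann-type elimination, in which the lactone CH2 is the only enolisable position (the epoxy ester has no α-hydrogen), its lithium enolate adds to the iminium salt at −78 °C, and quaternisation followed by mild base gives the exocyclic C11=C13 alkene, destroying the transient C11 centre.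

Step 15
Reactants: 28 (3S,6R,7R,8R)-8β-[(2S,3S)-2,3-epoxy-2-methylbutanoyloxy]-3β-(tert-butyldimethylsilyloxy)germacra-1(10)E,4Z,11(13)-trien-12,6α-olide
Product: 29 (3S,6R,7R,8R)-8β-[(2S,3S)-2,3-epoxy-2-methylbutanoyloxy]-3β-hydroxygermacra-1(10)E,4Z,11(13)-trien-12,6α-olide
Conditions: HF·pyridine, pyridine, THF, 0 °C → rt
Reagents that add atoms: none
Why: Fluoride-mediated silyl ether cleavage under pyridine-buffered conditions (Si–F bond formation), which retain C3 and leave the esters, the unsaturated lactone and the epoxy ester intact.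

Step 16
Reactants: 29 (3S,6R,7R,8R)-8β-[(2S,3S)-2,3-epoxy-2-methylbutanoyloxy]-3β-hydroxygermacra-1(10)E,4Z,11(13)-trien-12,6α-olide
Product: 30 (3S,6R,7R,8R)-8β-[(2S,3S)-2,3-epoxy-2-methylbutanoyloxy]-3β-(2-methylpropanoyloxy)germacra-1(10)E,4Z,11(13)-trien-12,6α-olide
Conditions: isobutyric anhydride, Et3N, DMAP (cat.), CH2Cl2, 0 °C
Reagents that add atoms: isobutyric anhydride, CC(C)C(=O)OC(=O)C(C)C
Why: DMAP-catalysed acylation of the secondary allylic 3β-alcohol by the anhydride, with retention at C3.

Step 17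
Reactants: 30 (3S,6R,7R,8R)-8β-[(2S,3S)-2,3-epoxy-2-methylbutanoyloxy]-3β-(2-methylpropanoyloxy)germacra-1(10)E,4Z,11(13)-trien-12,6α-olide
Product: 31 CNP0117882.1 [(1R,3S,6R,7R,8R,10R)-1β,10α-epoxy-8β-[(2S,3S)-2,3-epoxy-2-methylbutanoyloxy]-3β-(2-methylpropanoyloxy)germacra-4Z,11(13)-dien-12,6α-olide]
Conditions: mCPBA (1.05 equiv), NaHCO3, CH2Cl2, 0 °C
Reagents that add atoms: meta-chloroperbenzoic acid, OOC(=O)c1cccc(Cl)c1
Why: Prilezhaev epoxidation, in which the peracid attacks the most electron-rich alkene, the isolated trisubstituted C1=C10 (C4=C5 is deactivated by two allylic acyloxy groups and C11=C13 by conjugation), from the peripheral face of the conformer with C14 on the β face, giving the trans 1β,10α-epoxide (1R,10R) by syn addition to the E alkene.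

Compound list
1 | (S)-(+)-carvone | CC1=CC[C@@H](CC1=O)C(C)=C | starting material
2 | (1S,5S)-cis-carveol | CC1=CC[C@@H](C[C@@H]1O)C(C)=C | intermediate
3 | (1S,5S)-cis-carveol tert-butyldimethylsilyl ether | CC1=CC[C@@H](C[C@@H]1O[Si](C)(C)C(C)(C)C)C(C)=C | intermediate
4 | (4S,6S)-4-(tert-butyldimethylsilyloxy)-3-methyl-6-(prop-1-en-2-yl)cyclohex-2-en-1-one | CC1=CC(=O)[C@@H](C[C@@H]1O[Si](C)(C)C(C)(C)C)C(C)=C | intermediate
5 | vinylmagnesium bromide | C=C[Mg]Br | starting material
6 | (1S,4S,6S)-4-(tert-butyldimethylsilyloxy)-1-ethenyl-3-methyl-6-(prop-1-en-2-yl)cyclohex-2-en-1-ol (vinyl trans to isopropenyl) | CC1=C[C@@](O)(C=C)[C@@H](C[C@@H]1O[Si](C)(C)C(C)(C)C)C(C)=C | intermediate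
7 | potassium alkoxide of 6 | CC1=C[C@@]([O-])(C=C)[C@@H](C[C@@H]1O[Si](C)(C)C(C)(C)C)C(C)=C.[K+] | intermediate (not isolated)
8 | potassium enolate of (2Z,4S,6E)-4-(tert-butyldimethylsilyloxy)-3,7-dimethylcyclodeca-2,6-dien-1-one (C6–C7 enolate, O cis to C8) | [K+].[O-]/C1=C\CC/C(C)=C/C[C@H](O[Si](C)(C)C(C)(C)C)/C(C)=C\1 | intermediate (not isolated)
9 | (1Z,5E,8S,9Z)-8-(tert-butyldimethylsilyloxy)-5,9-dimethyl-1-(trimethylsilyloxy)cyclodeca-1,5,9-triene | C[Si](C)(C)O/C1=C\CC/C(C)=C/C[C@H](O[Si](C)(C)C(C)(C)C)/C(C)=C\1 | intermediate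
10 | (2Z,4S,6E,9E)-4-(tert-butyldimethylsilyloxy)-3,7-dimethylcyclodeca-2,6,9-trien-1-one (key-step precursor) | C1/C=C(\C)C/C=C/C(=O)/C=C(/C)[C@H]1O[Si](C)(C)C(C)(C)C | intermediate
11 | bis(pinacolato)diboron | CC1(C)OB(OC1(C)C)B1OC(C)(C)C(C)(C)O1 | starting material
12 | methyl bromoacetate | BrCC(=O)OC | starting material
13 | lithium enolate of the (3S,8R)-8-boryl dienone (C6–C7 enolate, geometry left open) | [Li+].[O-]C1/C=C(/C)[C@@H](O[Si](C)(C)C(C)(C)C)C/C=C(\C)C[C@@H](B2OC(C)(C)C(C)(C)O2)C=1 | intermediate (not isolated)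
14 | methyl 2-[(1R,2R,4E,7S,8Z)-7-(tert-butyldimethylsilyloxy)-4,8-dimethyl-10-oxo-2-(4,4,5,5-tetramethyl-1,3,2-dioxaborolan-2-yl)cyclodeca-4,8-dien-1-yl]acetate (key-step product; 3S,7R,8R in germacrane numbering) | O=C1/C=C(/C)[C@@H](O[Si](C)(C)C(C)(C)C)C/C=C(\C)C[C@@H](B2OC(C)(C)C(C)(C)O2)[C@H]1CC(=O)OC | intermediate
15 | (3S,6S,7R,8R)-6α-hydroxy methyl ester of 14 | O[C@@H]1/C=C(/C)[C@@H](O[Si](C)(C)C(C)(C)C)C/C=C(\C)C[C@@H](B2OC(C)(C)C(C)(C)O2)[C@H]1CC(=O)OC | intermediate (not isolated)
16 | (3S,6S,7R,8R)-8β-(pinacolboryl)-3β-(tert-butyldimethylsilyloxy)-13-norgermacra-1(10)E,4Z-dien-12,6α-olide | C1C(=O)O[C@@H]2/C=C(/C)[C@@H](O[Si](C)(C)C(C)(C)C)C/C=C(\C)C[C@@H](B3OC(C)(C)C(C)(C)O3)[C@@H]12 | intermediate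
17 | 8β-O-(pinacolboryl) ether of 18 (borate ester) | C1C(=O)O[C@@H]2/C=C(/C)[C@@H](O[Si](C)(C)C(C)(C)C)C/C=C(\C)C[C@@H](OB3OC(C)(C)C(C)(C)O3)[C@@H]12 | intermediate (not isolated)
18 | (3S,6R,7R,8R)-8β-hydroxy-3β-(tert-butyldimethylsilyloxy)-13-norgermacra-1(10)E,4Z-dien-12,6α-olide | C1C(=O)O[C@@H]2/C=C(/C)[C@@H](O[Si](C)(C)C(C)(C)C)C/C=C(\C)C[C@@H](O)[C@@H]12 | intermediate
19 | angelic acid [(Z)-2-methylbut-2-enoic acid] | C/C=C(/C)C(O)=O | starting material
20 | (Z)-2-methylbut-2-en-1-ol | C/C=C(/C)CO | intermediate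
21 | [(2R,3S)-2,3-dimethyloxiran-2-yl]methanol | OC[C@@]1(C)O[C@H]1C | intermediate
22 | (2S,3S)-2,3-dimethyloxirane-2-carboxylic acid (epoxyangelic acid) | OC(=O)[C@@]1(C)O[C@H]1C | intermediate
23 | (2S,3S)-2,3-dimethyloxirane-2-carboxylic 2,4,6-trichlorobenzoic anhydride | O=C(OC(=O)[C@@]1(C)O[C@H]1C)c1c(Cl)cc(Cl)cc1Cl | intermediate (not isolated)
24 | (3S,6R,7R,8R)-8β-[(2S,3S)-2,3-epoxy-2-methylbutanoyloxy]-3β-(tert-butyldimethylsilyloxy)-13-norgermacra-1(10)E,4Z-dien-12,6α-olide | C1C(=O)O[C@@H]2/C=C(/C)[C@@H](O[Si](C)(C)C(C)(C)C)C/C=C(\C)C[C@@H](OC(=O)[C@@]3(C)O[C@H]3C)[C@@H]12 | intermediate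
25 | lithium enolate of lactone 24 | C1=C([O-])O[C@@H]2/C=C(/C)[C@@H](O[Si](C)(C)C(C)(C)C)C/C=C(\C)C[C@@H](OC(=O)[C@@]3(C)O[C@H]3C)[C@@H]12.[Li+] | intermediate (not isolated)
26 | 11-(dimethylaminomethyl) lactone (Mannich base, C11 configuration immaterial) | CN(C)CC1C(=O)O[C@@H]2/C=C(/C)[C@@H](O[Si](C)(C)C(C)(C)C)C/C=C(\C)C[C@@H](OC(=O)[C@@]3(C)O[C@H]3C)[C@@H]12 | intermediate (not isolated)
27 | trimethylammonium iodide of 26 (methiodide) | C[N+](C)(C)CC1C(=O)O[C@@H]2/C=C(/C)[C@@H](O[Si](C)(C)C(C)(C)C)C/C=C(\C)C[C@@H](OC(=O)[C@@]3(C)O[C@H]3C)[C@@H]12.[I-] | intermediate (not isolated)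
28 | (3S,6R,7R,8R)-8β-[(2S,3S)-2,3-epoxy-2-methylbutanoyloxy]-3β-(tert-butyldimethylsilyloxy)germacra-1(10)E,4Z,11(13)-trien-12,6α-olide | C=C1C(=O)O[C@@H]2/C=C(/C)[C@@H](O[Si](C)(C)C(C)(C)C)C/C=C(\C)C[C@@H](OC(=O)[C@@]3(C)O[C@H]3C)[C@@H]12 | intermediate
29 | (3S,6R,7R,8R)-8β-[(2S,3S)-2,3-epoxy-2-methylbutanoyloxy]-3β-hydroxygermacra-1(10)E,4Z,11(13)-trien-12,6α-olide | C=C1C(=O)O[C@@H]2/C=C(/C)[C@@H](O)C/C=C(\C)C[C@@H](OC(=O)[C@@]3(C)O[C@H]3C)[C@@H]12 | intermediate
30 | (3S,6R,7R,8R)-8β-[(2S,3S)-2,3-epoxy-2-methylbutanoyloxy]-3β-(2-methylpropanoyloxy)germacra-1(10)E,4Z,11(13)-trien-12,6α-olide | C=C1C(=O)O[C@@H]2/C=C(/C)[C@@H](OC(=O)C(C)C)C/C=C(\C)C[C@@H](OC(=O)[C@@]3(C)O[C@H]3C)[C@@H]12 | intermediate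
31 | CNP0117882.1, (1R,3S,6R,7R,8R,10R)-1β,10α-epoxy-8β-[(2S,3S)-2,3-epoxy-2-methylbutanoyloxy]-3β-(2-methylpropanoyloxy)germacra-4Z,11(13)-dien-12,6α-olide | C=C1C(=O)O[C@@H]2/C=C(/C)[C@@H](OC(=O)C(C)C)C[C@H]3O[C@]3(C)C[C@@H](OC(=O)[C@@]3(C)O[C@H]3C)[C@@H]12 | target

Total step count: 17. Longest linear sequence: 14 steps (steps 1–9 and 13–17, from (S)-carvone); the side-chain acid takes steps 10–12.

Steps most likely to fail

1. Step 7 (Proposed new method). The enolate released after boryl addition may be protonated or alkylated on oxygen instead of on C7, may alkylate with poor facial selectivity, or the trienone may isomerise through deprotonation at C9 before the copper–boryl species adds. Fallback with known chemistry, setting out from 10: the borylation would be run under the established protic turnover conditions (CuCl, the same ligand, catalytic NaOtBu, 11, MeOH, THF, 0 °C), which protonate the copper enolate and should give the isolable β-boryl ketone, (3S,8R)-8-(pinacolboryl)-4-silyloxy dienone F1. Its kinetic lithium enolate (LiHMDS, THF, −78 °C; C7 is the only sp3 α-carbon) would then be alkylated with 12 in THF/DMPU, anti to the boryl group, which comes back to the route at 14.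

2. Step 8. Hydride addition to C6 may show poor facial selectivity, which would lead into the cis-fused lactone series. Fallback, setting out from 14: the C–B bond would be oxidised first (NaBO3·4H2O, THF/H2O, 0 °C) to the β-hydroxy ketone, (3S,7R,8R)-8β-hydroxy keto ester F2. Internal hydride delivery from the C8 hydroxyl (Me4NBH(OAc)3, MeCN/AcOH, −30 °C, Evans–Saksena reduction) should fix C6 anti to C8 and give the 6α,8β-diol ester F3. PPTS in CH2Cl2 would then close the 12,6-lactone, which comes back to the route at 18 and replaces steps 8 and 9. The regiochemistry of this closure (C6–OH over C8–OH) would have to be confirmed.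

3. Step 6. β-Hydride elimination may give the Z-enone, palladium hydride may move the double bonds into the skipped C8–C10 region, or the enol ether may simply be hydrolysed to the saturated ketone. Fallback, setting out from 9: selenenylation of the silyl enol ether (PhSeCl, CH2Cl2, −78 °C) should give the 7-(phenylselanyl) ketone F4. Oxidation (H2O2, pyridine, CH2Cl2, 0 °C) and syn elimination of the selenoxide, which avoids palladium hydride, would come back to the route at 10.

Further compounds
F1 | step 7 | (2Z,4S,6E,9R)-4-(tert-butyldimethylsilyloxy)-3,7-dimethyl-9-(4,4,5,5-tetramethyl-1,3,2-dioxaborolan-2-yl)cyclodeca-2,6-dien-1-one | O=C1/C=C(/C)[C@@H](O[Si](C)(C)C(C)(C)C)C/C=C(\C)C[C@@H](B2OC(C)(C)C(C)(C)O2)C1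
F2 | step 8 | methyl 2-[(1R,2R,4E,7S,8Z)-7-(tert-butyldimethylsilyloxy)-2-hydroxy-4,8-dimethyl-10-oxocyclodeca-4,8-dien-1-yl]acetate | O=C1/C=C(/C)[C@@H](O[Si](C)(C)C(C)(C)C)C/C=C(\C)C[C@@H](O)[C@H]1CC(=O)OC
F3 | step 8 | methyl 2-[(3S,6R,7R,8R)-6α,8β-dihydroxy-3β-(tert-butyldimethylsilyloxy)germacra-1(10)E,4Z-dien-7-yl]acetate (anti-1,3-diol ester, germacrane numbering) | O[C@@H]1/C=C(/C)[C@@H](O[Si](C)(C)C(C)(C)C)C/C=C(\C)C[C@@H](O)[C@H]1CC(=O)OC
F4 | step 6 | (2Z,4S,6E)-4-(tert-butyldimethylsilyloxy)-3,7-dimethyl-10-(phenylselanyl)cyclodeca-2,6-dien-1-one (selenium-bearing centre unassigned) | O=C1/C=C(/C)[C@@H](O[Si](C)(C)C(C)(C)C)C/C=C(\C)CCC1[Se]c1ccccc1
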